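Readings and results come from a simulation on assumed constants, and the scatter is random.

Two constants read from the earlier runs carry this reckoning: one says how fast mass goes missing, the other where the main step comes to balance.

| setting | Monday's | Sunday's | Thursday's | oak | cedar | alder | elm |
|---|---|---|---|---|---|---|---|
| starting material | 0.087 M | 0.14 M | 0.21 M | 0.25 M | 0.25 M | 0.068 M | 0.068 M |
| coupling partner | 0.90 equiv | 0.90 equiv | 0.90 equiv | 0.900 equiv | 0.900 equiv | 0.900 equiv | 0.900 equiv |
| catalyst | 1.1 mol% | 1.1 mol% | 1.1 mol% | 1.1 mol% | 1.1 mol% | 1.1 mol% | 1.1 mol% |
| temperature | 0 °C | 15 °C | 0 °C | 5 °C | 25 °C | 5 °C | 25 °C |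
| remark | run made earlier | run made earlier | run made earlier |  |  |  |  |
| time |  |  |  | 6.0 h | 6.0 h | 6.0 h | 6.0 h |

| run | time / h | target / % | starting material / % |
|---|---|---|---|
| Monday's | 1.50 | 16.5 | 81.5 |
| Monday's | 5.00 | 32.6 | 55.9 |
| Monday's | 8.00 | 36.1 | 43.0 |
| Monday's | 15.0 | 37.8 | 27.2 |
| Sunday's | 0.500 | 25.9 | 66.4 |
| Sunday's | 1.33 | 36.6 | 40.4 |
| Sunday's | 3.00 | 35.9 | 20.2 |
| Sunday's | 6.00 | 29.5 | 10.8 |
| Thursday's | 3.00 | 51.2 | 27.2 |
| Thursday's | 6.00 | 50.3 | 15.9 |
| Thursday's | 10.0 | 45.0 | 11.2 |
| Thursday's | 15.0 | 39.3 | 8.2 |

(standard deviation of a reading: 0.3 percentage points)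



1. all flasks from highest to lowest amount of target, in percent of the starting material charged, at 6.0 h (oak / cedar / alder / elm)
2. the same order at 20 min (oak / cedar / alder / elm)
3. the amount of target, in percent of the starting material charged of the flask you put first, at 6.0 h
4. the amount of target, in percent of the starting material charged of the flask you put last, at 6.0 h

With the main step alone, starting material and coupling partner give target over the catalyst, and the partner is the limiting reagent, so target in oak tops out at 90.0%.

Next I add the falling back of target, but for that I must know the free partner, and the readings don't show it. Mass is missing, so I call the charge less starting material and target the gap. In Thursday's run, from 3.00 h to 6.00 h, the gap grows at 1.77 M⁻¹ h⁻¹ per unit of starting concentration, starting material and target. Monday's run, charged at another strength, reads 1.79 M⁻¹ h⁻¹ from 8.00 h to 15.0 h. So I read the gap as starting material and target leaving in pairs, and free partner as its charge less target less half the gap.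

Target divided by free starting material and free partner then reads 93.3 M⁻¹ at the last reading of Thursday's run and 63.7 M⁻¹ at the last reading of Sunday's run. Taking its logarithm as straight in temperature gives 82.2 M⁻¹ for oak, the balance quotient, an equilibrium constant as far as readings show one: the value of that division at which the main step stands still. With it, the ceiling for target in oak falls to 75.2%.

Last comes the loss. At Thursday's constant and oak's ceiling, I estimate the gap in oak at 49.5% by 6.0 h, assuming that the falling starting material and the warmer bath offset each other. Balancing what that gap leaves free, I commit to 41.8% target in oak.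

The forecast gives oak > alder > cedar > elm at 6.0 h and cedar > oak > elm > alder at 20 min, with 45% first, above my figure for oak, and 12.5% last, and says “Cedar peaks early, then decays to about 18%”.

The flasks give oak > alder > elm > cedar at 6.0 h and cedar > oak > elm > alder at 20 min, with 43.6% in oak and 14.6% in cedar.

    starting material + target → side product (k = 10.0 M⁻¹ h⁻¹, Ea = 63.0 kJ mol⁻¹)
    starting material + coupling partner + catalyst ⇌ target + catalyst, rate k2*[starting material]*[coupling partner]*[catalyst] forward; the back reaction follows from the equilibrium constant (K = 51.0 M⁻¹, k = 7900 M⁻² h⁻¹, Ea = 38.0 kJ mol⁻¹, ΔH = −11.0 kJ mol⁻¹)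
    (constants at 25 °C)

Taking away the passing of starting material and target into side product lifts cedar from 14.6% to 70.9%, so cedar's low target comes mainly from that step. At 6.00 h, oak's own quotient is 81.8 M⁻¹, level with the carried 82.2 M⁻¹. The neighbour of oak with 0.28 mol% of catalyst stands far lower at that time, at 25.6 M⁻¹, so its main step is still short of balance, with 32.7% target.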